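The 20-membered lactone ring is closed at C16–C17, inside the stereochemically silent dodecamethylene bridge C7–C18. The step exploits the fact that C17 lies two carbons from the lactone carbinol C19: a C19 vinyl carbinol ester (C17=C18) gives, by anti-Markovnikov hydroboration, a primary C17 borane that couples intramolecularly with a primary C16 bromide (alkyl–alkyl Suzuki–Miyaura macrocyclisation). One operation converts an open-chain ester, in which the Z-enoate, the C4 silyl ether, the trans-C5–C6 epoxide and the silylated syn,syn-triol are complete, into the macrolide. This ester comes from zinc–ProPhenol addition of the C19 propiolate to a C4–C16 epoxy aldehyde and Lindlar reduction.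

Key step: step 13

Remark on numbering: macrolide numbering is used throughout (C1 lactone carbonyl, C19 lactone carbinol, C24 methyl); CIP letters at C5, C19 and C21 change with silylation, acylation or the C17 substituent without any change in spatial arrangement.
Assumption: the facial senses of the ProPhenol–ZnMe2 alkynylation (step 10) and of the CBS reduction (step 5) are taken from the usual models; if either delivers the other carbinol, the enantiomeric ligand is used.

Step 1
Reactants: 1 ethyl (R)-3-hydroxybutanoate; 2 N-methoxy-N-methylacetamide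
Product: 3 (5R)-5-hydroxy-N-methoxy-N-methyl-3-oxohexanamide
Conditions: LiN(iPr)2 (3.6 equiv), 2 (3.5 equiv), THF, −78 °C; then 1, −78 to −40 °C; aq. NH4Cl
Reagents that add atoms: none
Why: Claisen-type C-acylation of the amide lithium enolate by the ester of 1 (its hydroxyl masked as the lithium alkoxide), in which the β-keto amide is held as its enolate so that no second addition occurs and the C23 stereocentre is carried through unchanged.

Step 2
Reactants: 3
Product: 4 (3R,5R)-3,5-dihydroxy-N-methoxy-N-methylhexanamide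
Conditions: Et2BOMe (1.1 equiv), THF/MeOH 4:1, −78 °C; NaBH4 (1.2 equiv); MeOH co-evaporation
Reagents that add atoms: none
Why: Narasaka–Prasad reduction, in which Et2BOMe locks the β-hydroxy ketone in a six-membered boron chelate and NaBH4 attacks axially, which should set C21 1,3-syn to C23.

Step 3
Reactants: 4
Product: 5 (3R,5R)-3,5-bis[(tert-butyldimethylsilyl)oxy]-N-methoxy-N-methylhexanamide
Conditions: TBSOTf (2.5 equiv), 2,6-lutidine, CH2Cl2, −78 to 0 °C
Reagents that add atoms: tert-butyldimethylsilyl trifluoromethanesulfonate (TBSOTf), CC(C)(C)[Si](C)(C)OS(=O)(=O)C(F)(F)F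
Why: Silylation of both secondary alcohols by the reactive silyl triflate, to which the Weinreb amide is inert.

Step 4
Reactants: 5
Product: 6 (5R,7R)-5,7-bis[(tert-butyldimethylsilyl)oxy]oct-1-en-3-one
Conditions: CH2=CHMgBr (1.8 equiv), THF, −78 to 0 °C; inverse quench into cold 1 M HCl
Reagents that add atoms: vinylmagnesium bromide, C=C[Mg]Br
Why: Weinreb ketone synthesis, in which the magnesium chelate of the tetrahedral adduct stops at the ketone stage and the acidic inverse quench keeps the released amine from adding to the enone.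

Step 5
Reactants: 6
Product: 7 (3R,5S,7R)-5,7-bis[(tert-butyldimethylsilyl)oxy]oct-1-en-3-ol
Conditions: (S)-2-methyl-CBS-oxazaborolidine (0.5 equiv), catecholborane (1.8 equiv), toluene, −78 °C
Reagents that add atoms: none
Why: Corey–Bakshi–Shibata reduction, in which the oxazaborolidine–borane complex delivers hydride to one carbonyl face with the vinyl group as the larger substituent, which should set C19 under reagent control, while catecholborane at low temperature avoids hydroboration of the vinyl group.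

Step 6
Reactants: 7; 8 propiolic acid
Product: 9 (3R,5S,7R)-5,7-bis[(tert-butyldimethylsilyl)oxy]oct-1-en-3-yl prop-2-ynoate
Conditions: DCC (1.3 equiv), DMAP (5 mol%), CH2Cl2, −20 to 0 °C
Reagents that add atoms: none
Why: Steglich esterification at low temperature with little DMAP, which suppresses conjugate addition to the propiolate and leaves C19 untouched because its C–O bond is not broken.

Step 7
Reactants: 10 11-bromoundecan-1-ol
Product: 11 11-bromoundecanal
Conditions: TEMPO (10 mol%), PhI(OAc)2 (1.1 equiv), CH2Cl2, rt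
Reagents that add atoms: none
Why: TEMPO/oxoammonium oxidation, which should stop at the aldehyde and not touch the primary bromide.

Step 8
Reactants: 11
Product: 12 (2E)-13-bromotridec-2-enal
Conditions: Ph3P=CHCHO (1.1 equiv), toluene, 80 °C
Reagents that add atoms: (triphenylphosphoranylidene)acetaldehyde, O=CC=P(c1ccccc1)(c1ccccc1)c1ccccc1
Why: Wittig olefination with the stabilised formylmethylene ylide, which should give the (E)-enal (C4–C6).

Step 9
Reactants: 12
Product: 13 (2R,3S)-3-(10-bromodecyl)oxirane-2-carbaldehyde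
Conditions: (R)-2-[bis(3,5-bis(trifluoromethyl)phenyl)(trimethylsilyloxy)methyl]pyrrolidine (10 mol%), 35% aq. H2O2 (1.3 equiv), CH2Cl2, rt; used crude
Reagents that add atoms: hydrogen peroxide, OO
Why: Organocatalytic iminium–enamine epoxidation of the enal, in which the (R)-diarylprolinol silyl ether shields one face of the iminium ion so that hydroperoxide adds to C6 from the open face and the enamine closes the oxirane, setting C5 and C6 as the trans-epoxide.

Step 10
Reactants: 9; 13
Product: 14 (3R,5S,7R)-5,7-bis[(tert-butyldimethylsilyl)oxy]oct-1-en-3-yl (4R)-4-[(2S,3S)-3-(10-bromodecyl)oxiran-2-yl]-4-hydroxybut-2-ynoate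
Conditions: (R,R)-ProPhenol (20 mol%), ZnMe2 (3 equiv), Ph3P=O (40 mol%), 9 (1.5 equiv, excess recovered), toluene, 0 °C
Reagents that add atoms: none
Why: ProPhenol–zinc-catalysed asymmetric alkynylation, in which the dinuclear zinc alkoxide binds the aldehyde and the zinc acetylide of 9 and delivers the alkyne to one carbonyl face, which should set C4 (R) under catalyst control over any intrinsic Felkin–Anh bias of the epoxy aldehyde.

Step 11
Reactants: 14
Product: 15 (3R,5S,7R)-5,7-bis[(tert-butyldimethylsilyl)oxy]oct-1-en-3-yl (4R)-4-[(2R,3S)-3-(10-bromodecyl)oxiran-2-yl]-4-[(tert-butyldimethylsilyl)oxy]but-2-ynoate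
Conditions: TBSOTf (1.3 equiv), 2,6-lutidine, CH2Cl2, −78 °C
Reagents that add atoms: tert-butyldimethylsilyl trifluoromethanesulfonate (TBSOTf), CC(C)(C)[Si](C)(C)OS(=O)(=O)C(F)(F)F
Why: Silylation of the propargylic alcohol at −78 °C, which blocks later butenolide formation and Payne rearrangement and, being buffered by lutidine, should leave the epoxide intact.

Step 12
Reactants: 15
Product: 16 (3R,5S,7R)-5,7-bis[(tert-butyldimethylsilyl)oxy]oct-1-en-3-yl (2Z,4R)-4-[(2R,3S)-3-(10-bromodecyl)oxiran-2-yl]-4-[(tert-butyldimethylsilyl)oxy]but-2-enoate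
Conditions: H2 (1 atm), Pd/CaCO3 poisoned with Pb(OAc)2 (Lindlar catalyst), quinoline, EtOAc, 0 °C to rt, stopped after 1 equiv H2
Reagents that add atoms: none
Why: Lindlar semi-hydrogenation, in which syn delivery of H2 to the strongly adsorbing conjugated ynoate gives the Z-enoate while quinoline poisoning and the hydrogen limit should spare the monosubstituted C17=C18 alkene and the C–Br bond.

Step 13
Reactants: 16
Product: 18 (2Z,4R,5R,6S,19S,21S,23R)-4,21,23-tris[(tert-butyldimethylsilyl)oxy]-5,6-epoxytetracos-2-en-19-olide, via C17 B-alkyl-9-BBN borane 17 (not isolated)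
Conditions: 9-BBN dimer (0.75 equiv), THF, 0 °C to rt, 4 h; then syringe-pump addition (12 h) to Pd(OAc)2 (20 mol%), PCy3 (40 mol%), K3PO4·H2O (3 equiv), THF, rt to 40 °C, final 2 mM
Reagents that add atoms: none
Why: 9-BBN adds to the only monosubstituted alkene (C17=C18) and places boron on terminal C17, the conjugated, silyloxy-shielded Z-enoate and the epoxide being inert to this hindered borane; zerovalent palladium carrying PCy3 then inserts into the primary C16–Br bond in an SN2-type oxidative addition, the phosphate/hydroxide-activated borate transfers the C17 alkyl group to divalent palladium, and reductive elimination forms C16–C17. The closest known reaction type is the alkyl–alkyl Suzuki–Miyaura coupling of primary alkyl bromides bearing β-hydrogens with B-alkyl-9-BBN reagents, here run intramolecularly in the manner of B-alkyl Suzuki–Miyaura macrocyclisations. One ring is closed, the 20-membered lactone, end to end by reductive elimination from a 21-membered dialkylpalladium ring. No stereocentre is formed, and the six existing ones are remote from the reacting carbons and not epimerisable under hydrated K3PO4 at room temperature. The step needs ring closure to outrun oligomerisation and β-hydride elimination, which slow addition at about 2 mM, the bulky electron-rich PCy3 and the strain-free dodecamethylene bridge should secure. Complete hydroboration before palladium is added removes the allylic ester, so that no π-allyl ionisation at C19 can compete, and the mild base leaves lactone, Z-enoate, epoxide and silyl ethers intact.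

Step 14
Reactants: 18
Product: 19 (2Z,4R,5S,6S,19S,21R,23R)-5,6-epoxy-4,21,23-trihydroxytetracos-2-en-19-olide
Conditions: HF·pyridine, pyridine, THF, 0 °C to rt
Reagents that add atoms: none
Why: Fluoride-driven cleavage of the three Si–O bonds under pyridine-buffered, non-basic conditions, which should avoid epoxide opening and translactonisation of the 4-hydroxy-Z-enoate to a butenolide.

Compound list
1 | ethyl (R)-3-hydroxybutanoate | C[C@@H](O)CC(=O)OCC | starting material
2 | N-methoxy-N-methylacetamide | CC(=O)N(C)OC | starting material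
3 | (5R)-5-hydroxy-N-methoxy-N-methyl-3-oxohexanamide | C[C@@H](O)CC(=O)CC(=O)N(C)OC | intermediate
4 | (3R,5R)-3,5-dihydroxy-N-methoxy-N-methylhexanamide | C[C@@H](O)C[C@@H](O)CC(=O)N(C)OC | intermediate
5 | (3R,5R)-3,5-bis[(tert-butyldimethylsilyl)oxy]-N-methoxy-N-methylhexanamide | C[C@@H](O[Si](C)(C)C(C)(C)C)C[C@@H](O[Si](C)(C)C(C)(C)C)CC(=O)N(C)OC | intermediate
6 | (5R,7R)-5,7-bis[(tert-butyldimethylsilyl)oxy]oct-1-en-3-one | C[C@@H](O[Si](C)(C)C(C)(C)C)C[C@@H](O[Si](C)(C)C(C)(C)C)CC(=O)C=C | intermediate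
7 | (3R,5S,7R)-5,7-bis[(tert-butyldimethylsilyl)oxy]oct-1-en-3-ol | C[C@@H](O[Si](C)(C)C(C)(C)C)C[C@@H](O[Si](C)(C)C(C)(C)C)C[C@@H](O)C=C | intermediate
8 | propiolic acid (prop-2-ynoic acid) | C#CC(=O)O | starting material
9 | (3R,5S,7R)-5,7-bis[(tert-butyldimethylsilyl)oxy]oct-1-en-3-yl prop-2-ynoate | C[C@@H](O[Si](C)(C)C(C)(C)C)C[C@@H](O[Si](C)(C)C(C)(C)C)C[C@@H](OC(=O)C#C)C=C | intermediate
10 | 11-bromoundecan-1-ol | OCCCCCCCCCCCBr | starting material
11 | 11-bromoundecanal | O=CCCCCCCCCCCBr | intermediate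
12 | (2E)-13-bromotridec-2-enal | O=C/C=C/CCCCCCCCCCBr | intermediate
13 | (2R,3S)-3-(10-bromodecyl)oxirane-2-carbaldehyde | BrCCCCCCCCCC[C@@H]1O[C@H]1C=O | intermediate
14 | (3R,5S,7R)-5,7-bis[(tert-butyldimethylsilyl)oxy]oct-1-en-3-yl (4R)-4-[(2S,3S)-3-(10-bromodecyl)oxiran-2-yl]-4-hydroxybut-2-ynoate | C[C@@H](O[Si](C)(C)C(C)(C)C)C[C@@H](O[Si](C)(C)C(C)(C)C)C[C@@H](OC(=O)C#C[C@@H](O)[C@@H]1O[C@H]1CCCCCCCCCCBr)C=C | intermediate
15 | (3R,5S,7R)-5,7-bis[(tert-butyldimethylsilyl)oxy]oct-1-en-3-yl (4R)-4-[(2R,3S)-3-(10-bromodecyl)oxiran-2-yl]-4-[(tert-butyldimethylsilyl)oxy]but-2-ynoate | C[C@@H](O[Si](C)(C)C(C)(C)C)C[C@@H](O[Si](C)(C)C(C)(C)C)C[C@@H](OC(=O)C#C[C@@H](O[Si](C)(C)C(C)(C)C)[C@@H]1O[C@H]1CCCCCCCCCCBr)C=C | intermediate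
16 | (3R,5S,7R)-5,7-bis[(tert-butyldimethylsilyl)oxy]oct-1-en-3-yl (2Z,4R)-4-[(2R,3S)-3-(10-bromodecyl)oxiran-2-yl]-4-[(tert-butyldimethylsilyl)oxy]but-2-enoate | C[C@@H](O[Si](C)(C)C(C)(C)C)C[C@@H](O[Si](C)(C)C(C)(C)C)C[C@@H](OC(=O)/C=C\[C@@H](O[Si](C)(C)C(C)(C)C)[C@@H]1O[C@H]1CCCCCCCCCCBr)C=C | intermediate
17 | C17 B-alkyl-9-BBN borane: adduct of 9-BBN–H across C17=C18 of 16 with boron on C17, all stereocentres as in 16 | C[C@@H](O[Si](C)(C)C(C)(C)C)C[C@@H](O[Si](C)(C)C(C)(C)C)C[C@@H](OC(=O)/C=C\[C@@H](O[Si](C)(C)C(C)(C)C)[C@@H]1O[C@H]1CCCCCCCCCCBr)CCB1C2CCCC1CCC2 | intermediate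
18 | (2Z,4R,5R,6S,19S,21S,23R)-4,21,23-tris[(tert-butyldimethylsilyl)oxy]-5,6-epoxytetracos-2-en-19-olide | C[C@@H](O[Si](C)(C)C(C)(C)C)C[C@@H](O[Si](C)(C)C(C)(C)C)C[C@@H]1CCCCCCCCCCCC[C@@H]2O[C@H]2[C@H](O[Si](C)(C)C(C)(C)C)/C=C\C(=O)O1 | intermediate
19 | (2Z,4R,5S,6S,19S,21R,23R)-5,6-epoxy-4,21,23-trihydroxytetracos-2-en-19-olide | C[C@@H](O)C[C@@H](O)C[C@@H]1CCCCCCCCCCCC[C@@H]2O[C@H]2[C@H](O)/C=C\C(=O)O1 | target

Total step count: 14. Longest linear sequence: 11 steps (steps 1–6, then 10–14, from 1).

Steps most likely to fail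

Step 13. Intermolecular coupling may outrun ring closure at the low catalyst turnover that high dilution imposes. β-Hydride elimination or protodeboronation may consume the two termini, and free PCy3 may isomerise the Z-enoate by reversible conjugate addition. The fallback sets out from 16 and comes back at 18. Halide exchange (NaI, acetone, 50 °C) would give the C16 iodide, (3R,5S,7R)-5,7-bis[(tert-butyldimethylsilyl)oxy]oct-1-en-3-yl (2Z,4R)-4-[(tert-butyldimethylsilyl)oxy]-4-[(2R,3S)-3-(10-iododecyl)oxiran-2-yl]but-2-enoate F1. Nickel hydride catalysis (NiBr2·glyme, 4,4′-di-tert-butyl-2,2′-bipyridine, (EtO)2MeSiH, Na2CO3, DMA, rt, slow addition to 2 mM) would then add the C16 alkyl group and hydrogen across the C17=C18 vinyl group in the anti-Markovnikov sense (reductive olefin hydroalkylation). This forms the same C16–C17 bond without a borane or a phosphine and gives 18.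

Step 10. Facial selectivity may be poor if catalyst control does not dominate the intrinsic bias of the α,β-epoxy aldehyde, and the zinc Lewis acid may open the epoxide during the long reaction time. The fallback sets out from 9 and 13 and comes back at 14. The lithium acetylide of 9 (LiN(SiMe3)2, THF, −78 °C) would be added to 13 without control at C4 to give the C4-epimeric carbinols, (3R,5S,7R)-5,7-bis[(tert-butyldimethylsilyl)oxy]oct-1-en-3-yl (4RS)-4-[(2S,3S)-3-(10-bromodecyl)oxiran-2-yl]-4-hydroxybut-2-ynoate F2. Dess–Martin periodinane would converge the mixture to the ynone, (3R,5S,7R)-5,7-bis[(tert-butyldimethylsilyl)oxy]oct-1-en-3-yl 4-[(2R,3S)-3-(10-bromodecyl)oxiran-2-yl]-4-oxobut-2-ynoate F3. Midland reduction with (S)-Alpine-Borane (B-isopinocampheyl-9-BBN, THF, rt) would then set C4 under reagent control and return 14.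

Step 5. Discrimination between the vinyl and the CH2 substituent of the ketone may be low, and the vinyl group may be hydroborated in competition. The fallback sets out from 5 and comes back at 7. LiC≡CSiMe3 (THF, −78 °C) would convert 5 into the silyl ynone, (5R,7R)-5,7-bis[(tert-butyldimethylsilyl)oxy]-1-(trimethylsilyl)oct-1-yn-3-one F4. Noyori transfer hydrogenation (RuCl[(R,R)-TsDPEN](p-cymene), i-PrOH, rt) would give the propargylic alcohol, (3R,5S,7R)-5,7-bis[(tert-butyldimethylsilyl)oxy]-1-(trimethylsilyl)oct-1-yn-3-ol F5, under reagent control. K2CO3 in MeOH would remove the C-silyl group to give (3R,5S,7R)-5,7-bis[(tert-butyldimethylsilyl)oxy]oct-1-yn-3-ol F6. Semi-hydrogenation (H2, Pd/CaCO3 poisoned with Pb(OAc)2, quinoline) would then give 7.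

Further compounds
F1 | step 13 | (3R,5S,7R)-5,7-bis[(tert-butyldimethylsilyl)oxy]oct-1-en-3-yl (2Z,4R)-4-[(tert-butyldimethylsilyl)oxy]-4-[(2R,3S)-3-(10-iododecyl)oxiran-2-yl]but-2-enoate | C[C@@H](O[Si](C)(C)C(C)(C)C)C[C@@H](O[Si](C)(C)C(C)(C)C)C[C@@H](OC(=O)/C=C\[C@@H](O[Si](C)(C)C(C)(C)C)[C@@H]1O[C@H]1CCCCCCCCCCI)C=C
F2 | step 10 | (3R,5S,7R)-5,7-bis[(tert-butyldimethylsilyl)oxy]oct-1-en-3-yl (4RS)-4-[(2S,3S)-3-(10-bromodecyl)oxiran-2-yl]-4-hydroxybut-2-ynoate | C[C@@H](O[Si](C)(C)C(C)(C)C)C[C@@H](O[Si](C)(C)C(C)(C)C)C[C@@H](OC(=O)C#CC(O)[C@@H]1O[C@H]1CCCCCCCCCCBr)C=C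
F3 | step 10 | (3R,5S,7R)-5,7-bis[(tert-butyldimethylsilyl)oxy]oct-1-en-3-yl 4-[(2R,3S)-3-(10-bromodecyl)oxiran-2-yl]-4-oxobut-2-ynoate | C[C@@H](O[Si](C)(C)C(C)(C)C)C[C@@H](O[Si](C)(C)C(C)(C)C)C[C@@H](OC(=O)C#CC(=O)[C@@H]1O[C@H]1CCCCCCCCCCBr)C=C
F4 | step 5 | (5R,7R)-5,7-bis[(tert-butyldimethylsilyl)oxy]-1-(trimethylsilyl)oct-1-yn-3-one | C[C@@H](O[Si](C)(C)C(C)(C)C)C[C@@H](O[Si](C)(C)C(C)(C)C)CC(=O)C#C[Si](C)(C)C
F5 | step 5 | (3R,5S,7R)-5,7-bis[(tert-butyldimethylsilyl)oxy]-1-(trimethylsilyl)oct-1-yn-3-ol | C[C@@H](O[Si](C)(C)C(C)(C)C)C[C@@H](O[Si](C)(C)C(C)(C)C)C[C@@H](O)C#C[Si](C)(C)C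
F6 | step 5 | (3R,5S,7R)-5,7-bis[(tert-butyldimethylsilyl)oxy]oct-1-yn-3-ol | C[C@@H](O[Si](C)(C)C(C)(C)C)C[C@@H](O[Si](C)(C)C(C)(C)C)C[C@@H](O)C#C
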